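The route rests on cutting both C2–C1′ bonds. Each pyran ring C carries the same 4-hydroxyphenyl ring B on C2, next to O1, so that without the two rings B the skeleton is two 7,8-dioxygenated chromans joined from C4 of the upper unit to C6 of the lower one. In the key step both anomeric acetates of a hexa-O-benzyl bis(lactol acetate) are ionised and each O1-stabilised C2 oxocarbenium ion takes up a 4-benzyloxyphenyl group from zinc, which adds both rings B and both C2 stereocentres in one operation. The precursor is assembled from two daphnetin-type coumarins by rhodium-catalysed asymmetric conjugate addition, cis-dihydroxylation, benzylation and reductive acetylation.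

Key step: step 11

Remarks on the chemistry
- Stereochemical check: compounds 13, 17 and 18 share one geometry at upper C4 and at lower C3 and C4. In 17 and 18 the upper ring is 2,4-trans and the lower ring 2,3-cis-3,4-cis. No structure needed correction. The CIP label of upper C4 is R in every benzylated compound and S in 18, only because the two aryl groups change rank when O7 of the lower unit loses its benzyl group.
- Assumption: the sense of induction of (S)-SEGPHOS (step 6) and of the DHQD ligand (step 7) is taken from simple coumarins and (Z)-cinnamates. If a first run shows the opposite sense, the enantiomeric or pseudoenantiomeric ligand is used.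
- Design points for the precursor:
  - Upper C4 is too remote to steer the osmylation of the lower ring, so the diol is set under ligand control and purified as a diastereomer.
  - O3 and O4 of the β-hydroxy lactone are benzylated under neutral conditions.
  - Benzyl is kept on O3 and O4 because it is small and cannot participate at C2.
  - Both acetates are made in one flask, and the zinc reagent is used in excess.

Step 1
Reactants: 1 daphnetin
Product: 2 7,8-bis(benzyloxy)coumarin
Conditions: BnBr (2.4 equiv), K2CO3, DMF, 50 °C, N2
Reagents that add atoms: benzyl bromide, BrCc1ccccc1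
Why: Williamson etherification of the two phenols under carbonate leaves the coumarin lactone untouched and forms no stereocentre.

Step 2
Reactants: 3 2,3,4-trihydroxybenzaldehyde
Product: 4 3,4-bis(benzyloxy)-2-hydroxybenzaldehyde
Conditions: BnBr (2.05 equiv), K2CO3 (2.1 equiv), DMF, rt
Reagents that add atoms: benzyl bromide, BrCc1ccccc1
Why: Regioselective Williamson etherification, in which the C2 hydroxyl is hydrogen-bonded to the formyl group and is the least nucleophilic, so two equivalents of benzyl bromide take O3 and O4 as is usual for 2-acylpyrogallols.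

Step 3
Reactants: 4 3,4-bis(benzyloxy)-2-hydroxybenzaldehyde
Product: 5 3,4-bis(benzyloxy)-5-bromo-2-hydroxybenzaldehyde
Conditions: NBS (1.05 equiv), MeCN, 0 °C to rt
Reagents that add atoms: N-bromosuccinimide, O=C1CCC(=O)N1Br
Why: Electrophilic aromatic bromination goes to C5, which is para to the free hydroxyl and ortho to a benzyloxy group, whereas C6 is ortho to the formyl group and meta to the hydroxyl.

Step 4
Reactants: 5 3,4-bis(benzyloxy)-5-bromo-2-hydroxybenzaldehyde
Product: 7 7,8-bis(benzyloxy)-6-bromocoumarin, via ethyl 2-hydroxycinnamate 6 (not isolated)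
Conditions: Ph3P=CHCO2Et (1.3 equiv), PhNEt2, reflux (about 215 °C)
Reagents that add atoms: ethyl (triphenylphosphoranylidene)acetate, CCOC(=O)C=P(c1ccccc1)(c1ccccc1)c1ccccc1
Why: Wittig olefination of the salicylaldehyde with a stabilised ylide, followed at the boiling point of the amine by E/Z equilibration and lactonisation of the (Z)-cinnamate, is a standard one-pot coumarin synthesis and forms no stereocentre.

Step 5
Reactants: 7 7,8-bis(benzyloxy)-6-bromocoumarin
Product: 8 [7,8-bis(benzyloxy)-2-oxo-2H-chromen-6-yl]boronic acid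
Conditions: B2(OH)4 (3 equiv), KOAc (3 equiv), second-generation XPhos palladacycle precatalyst, chloro(2-dicyclohexylphosphino-2′,4′,6′-triisopropyl-1,1′-biphenyl)[2-(2′-amino-1,1′-biphenyl)]palladium (1 mol %), XPhos (2 mol %), EtOH, 80 °C
Reagents that add atoms: tetrahydroxydiboron, OB(O)B(O)O
Why: Miyaura-type palladium-catalysed borylation of the aryl bromide with tetrahydroxydiboron gives the boronic acid directly under acetate base, which the coumarin ring tolerates.

Step 6
Reactants: 8 [7,8-bis(benzyloxy)-2-oxo-2H-chromen-6-yl]boronic acid; 2 7,8-bis(benzyloxy)coumarin (4 equiv, excess recovered)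
Product: 9 (4R)-7,8-bis(benzyloxy)-4-[7,8-bis(benzyloxy)-2-oxo-2H-chromen-6-yl]chroman-2-one
Conditions: Rh(acac)(C2H4)2 (5 mol %), (S)-SEGPHOS (5.5 mol %), dioxane/H2O 10:1, 60 °C, slow addition of 8
Reagents that add atoms: none
Why: Hayashi–Miyaura rhodium-catalysed asymmetric 1,4-addition of an arylboronic acid to a coumarin, in which the aryl–rhodium species adds to C4 of 2, water protonates the oxa-π-allyl intermediate and the SEGPHOS ligand selects the enantioface that sets C4 as R, while the excess of 2 and the slow addition of 8 keep the aryl group from adding to the coumarin ring of 8 or of 9.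

Step 7
Reactants: 9 (4R)-bis-lactone with the lower coumarin ring intact
Product: 10 (3R,4R)-3,4-cis-diol of the lower lactone
Conditions: K2OsO2(OH)4 (5 mol %), DHQD-IND (15 mol %), NMO (1.5 equiv), acetone/H2O 8:1, 0 °C, slow addition of 9; aq Na2SO3; chromatography
Reagents that add atoms: N-methylmorpholine N-oxide, C[N+]1([O-])CCOCC1; water, O
Why: Sharpless-type ligand-accelerated osmium-catalysed dihydroxylation of the only C=C bond (C3=C4 of the lower coumarin) adds both oxygens syn, which fixes the 3,4-cis relation, and the DHQD ligand is relied on for the face, while upper C4 makes the two possible cis-diols diastereomers so that the (3S,4S) isomer is removed by chromatography.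

Step 8
Reactants: 10 (3R,4R)-diol bis-lactone
Product: 11 (3R,4R)-3,4,7,8-tetrakis(benzyloxy)-6-[(4R)-7,8-bis(benzyloxy)-2-oxochroman-4-yl]chroman-2-one
Conditions: 2-benzyloxy-1-methylpyridinium triflate (5 equiv), MgO (5 equiv), PhCF3, 85 °C
Reagents that add atoms: 2-benzyloxy-1-methylpyridinium triflate, C[n+]1ccccc1OCc1ccccc1.[O-]S(=O)(=O)C(F)(F)F
Why: Dudley benzylation releases a benzyl electrophile thermally under neutral conditions, so both secondary hydroxyls are etherified without the retro-aldol cleavage, β-elimination or C3 epimerisation that alkoxide conditions would cause in this β-hydroxy lactone, and without acid that could ionise the C4–OH bond.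

Step 9
Reactants: 11 hexa-O-benzyl bis-lactone
Product: 13 hexa-O-benzyl bis(lactol acetate), via bis(diisobutylaluminium lactolate) 12 (not isolated)
Conditions: iBu2AlH (2.3 equiv), CH2Cl2, −78 °C; then pyridine, DMAP, Ac2O, −78 to 0 °C
Reagents that add atoms: acetic anhydride, CC(=O)OC(C)=O
Why: Rychnovsky reductive acetylation, in which iBu2AlH adds once to each aryl lactone at −78 °C and the stable aluminium lactolates are acetylated in the same flask, gives both acetal centres as anomeric mixtures, which does not matter because ionisation erases them.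

Step 10
Reactants: 14 1-benzyloxy-4-bromobenzene
Product: 16 (4-benzyloxyphenyl)zinc bromide, via (4-benzyloxyphenyl)magnesium bromide 15 (not isolated)
Conditions: Mg, THF, 40 °C; ZnBr2 (1.05 equiv), THF, 0 °C to rt; THF removed, toluene added
Reagents that add atoms: zinc bromide, Br[Zn]Br
Why: Magnesium insertion gives the Grignard reagent and transmetalation with ZnBr2 gives the less basic arylzinc bromide, and the solvent exchange keeps THF from competing for the Lewis acid in the next step.

Step 11
Reactants: 13 hexa-O-benzyl bis(lactol acetate); 16 (4-benzyloxyphenyl)zinc bromide (6 equiv)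
Product: 17 octa-O-benzyl target
Conditions: 16 in toluene, CH2Cl2, −78 °C; BF3·OEt2 (4 equiv) added last; −78 to −45 °C; sat. aq NaHCO3 at −45 °C
Reagents that add atoms: none
Why: Proposed new method: BF3·OEt2 removes each anomeric acetate of 13 to give an oxocarbenium ion (C2=O1+), and the arylzinc bromide transfers its aryl group to C2 of each ion, which forms the two C2–C1′ bonds and closes no ring; the closest known reaction type is the Lewis-acid-promoted C-arylation of cyclic lactol acetates and glycosyl donors by arylzinc reagents through oxocarbenium ions, which has not been shown twofold or on benzo-fused lactol acetates. The upper cation places its C4 aryl substituent pseudoaxially to escape the peri C5–H, which screens the syn face of C2, so the aryl group is delivered anti to it and C2 becomes 2,4-trans. The lower cation, with its cis ether oxygens, should prefer the half-chair that holds O3 pseudoequatorial and O4 pseudoaxial, the arrangement that alkoxy groups favour in these positions, and axial capture through a chair-like transition state puts the aryl group on the face of both oxygens (all-cis). Both anomers of each acetate give the same ion, and the benzyl ethers cannot participate. The step needs ionisation at C2 and not at the benzylic C4–O bond of the lower ring, which is secured by the much better leaving group at C2, by having the nucleophile in excess before the Lewis acid is added, and by the cold quench.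

Step 12
Reactants: 17 octa-O-benzyl target
Product: 18 target (CNP0209379.1)
Conditions: H2 (1 atm), Pd(OH)2/C, THF/MeOH/pH 7 phosphate buffer, rt; filtration under argon
Reagents that add atoms: none
Why: Heterogeneous palladium-catalysed hydrogenolysis at room temperature in a neutral buffered medium cleaves the eight unhindered O–CH2Ph bonds and should spare the C4–O bond of the lower ring, the two C2–O1 bonds and all five stereocentres.

Compound list
1 | daphnetin (7,8-dihydroxycoumarin) | O=c1ccc2ccc(O)c(O)c2o1 | starting material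
2 | 7,8-bis(benzyloxy)coumarin (daphnetin dibenzyl ether) | O=c1ccc2ccc(OCc3ccccc3)c(OCc3ccccc3)c2o1 | intermediate
3 | 2,3,4-trihydroxybenzaldehyde | O=Cc1ccc(O)c(O)c1O | starting material
4 | 3,4-bis(benzyloxy)-2-hydroxybenzaldehyde | O=Cc1ccc(OCc2ccccc2)c(OCc2ccccc2)c1O | intermediate
5 | 3,4-bis(benzyloxy)-5-bromo-2-hydroxybenzaldehyde | O=Cc1cc(Br)c(OCc2ccccc2)c(OCc2ccccc2)c1O | intermediate
6 | ethyl 3-[3,4-bis(benzyloxy)-5-bromo-2-hydroxyphenyl]prop-2-enoate (E isomer drawn; E and Z equilibrate in the flask) | CCOC(=O)/C=C/c1cc(Br)c(OCc2ccccc2)c(OCc2ccccc2)c1O | intermediate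
7 | 7,8-bis(benzyloxy)-6-bromocoumarin | O=c1ccc2cc(Br)c(OCc3ccccc3)c(OCc3ccccc3)c2o1 | intermediate
8 | [7,8-bis(benzyloxy)-2-oxo-2H-chromen-6-yl]boronic acid | O=c1ccc2cc(B(O)O)c(OCc3ccccc3)c(OCc3ccccc3)c2o1 | intermediate
9 | (4R)-7,8-bis(benzyloxy)-4-[7,8-bis(benzyloxy)-2-oxo-2H-chromen-6-yl]chroman-2-one | O=C1C[C@@H](c2cc3ccc(=O)oc3c(OCc9ccccc9)c2OCc9ccccc9)c2ccc(OCc9ccccc9)c(OCc9ccccc9)c2O1 | intermediate
10 | (3R,4R)-7,8-bis(benzyloxy)-6-[(4R)-7,8-bis(benzyloxy)-2-oxochroman-4-yl]-3,4-dihydroxychroman-2-one (3,4-cis) | O=C1C[C@@H](c2cc3c(c(OCc9ccccc9)c2OCc9ccccc9)OC(=O)[C@H](O)[C@@H]3O)c2ccc(OCc9ccccc9)c(OCc9ccccc9)c2O1 | intermediate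
11 | (3R,4R)-3,4,7,8-tetrakis(benzyloxy)-6-[(4R)-7,8-bis(benzyloxy)-2-oxochroman-4-yl]chroman-2-one | O=C1C[C@@H](c2cc3c(c(OCc9ccccc9)c2OCc9ccccc9)OC(=O)[C@H](OCc9ccccc9)[C@@H]3OCc9ccccc9)c2ccc(OCc9ccccc9)c(OCc9ccccc9)c2O1 | intermediate
12 | bis(O-diisobutylaluminium) lactolate of 11 (both acetal carbons as mixtures) | CC(C)C[Al](CC(C)C)OC1C[C@@H](c2cc3c(c(OCc9ccccc9)c2OCc9ccccc9)OC(O[Al](CC(C)C)CC(C)C)[C@H](OCc9ccccc9)[C@@H]3OCc9ccccc9)c2ccc(OCc9ccccc9)c(OCc9ccccc9)c2O1 | intermediate
13 | (3R,4R)-6-[(4R)-2-acetoxy-7,8-bis(benzyloxy)chroman-4-yl]-3,4,7,8-tetrakis(benzyloxy)chroman-2-yl acetate (anomeric mixture at both C2; one anomer drawn) | CC(=O)O[C@H]2C[C@@H](c3cc4c(c(OCc9ccccc9)c3OCc9ccccc9)O[C@@H](OC(C)=O)[C@H](OCc9ccccc9)[C@@H]4OCc9ccccc9)c3ccc(OCc9ccccc9)c(OCc9ccccc9)c3O2 | intermediate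
14 | 1-benzyloxy-4-bromobenzene | Brc1ccc(OCc2ccccc2)cc1 | starting material
15 | (4-benzyloxyphenyl)magnesium bromide | Br[Mg]c1ccc(OCc2ccccc2)cc1 | intermediate
16 | (4-benzyloxyphenyl)zinc bromide | Br[Zn]c1ccc(OCc2ccccc2)cc1 | intermediate
17 | (2R,3R,4R)-3,4,7,8-tetrakis(benzyloxy)-2-(4-benzyloxyphenyl)-6-[(2S,4R)-7,8-bis(benzyloxy)-2-(4-benzyloxyphenyl)chroman-4-yl]chroman (upper ring 2,4-trans; lower ring all-cis) | O(Cc9ccccc9)c1ccc([C@@H]2C[C@@H](c3cc4c(c(OCc9ccccc9)c3OCc9ccccc9)O[C@H](c5ccc(OCc9ccccc9)cc5)[C@H](OCc9ccccc9)[C@@H]4OCc9ccccc9)c3ccc(OCc9ccccc9)c(OCc9ccccc9)c3O2)cc1 | intermediate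
18 | (2R,3R,4R)-2-(4-hydroxyphenyl)-6-[(2S,4S)-7,8-dihydroxy-2-(4-hydroxyphenyl)chroman-4-yl]chroman-3,4,7,8-tetrol | Oc1ccc([C@@H]2C[C@@H](c3cc4c(c(O)c3O)O[C@H](c3ccc(O)cc3)[C@H](O)[C@@H]4O)c3ccc(O)c(O)c3O2)cc1 | target

Total step count: 12. Longest linear sequence: 10 steps (steps 2, 3, 4, 5, 6, 7, 8, 9, 11, 12) from 2,3,4-trihydroxybenzaldehyde 3.

Steps most likely to fail

Step 11 (the new method). Three things may go wrong:
- the benzylic C4–O bond of the lower ring may ionise in competition with C2, before or after the aryl transfer;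
- the upper cation may lose a proton from C3 to give a 4H-chromene;
- the face selectivity at either C2 may be too low.

The fallback gives up the oxocarbenium arylation and builds each C2 centre from a ketone with known reactions; it sets out from 11 and comes back at 17.
- Both lactones of 11 would be opened with MeNH(OMe)·HCl and AlMe3 to the bis(Weinreb amide) bisphenol F1.
- An excess of the Grignard reagent 15 would convert F1 into the bis(aryl ketone) F2.
- Reagent-controlled reduction with the (S)-CBS oxazaborolidine and BH3·SMe2 should give the bis(carbinol) F3. Both carbinol centres need the same spatial sense of aryl group, chain and hydroxyl (labelled R in the upper chain and S in the lower one), so one catalyst enantiomer serves both.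
- A twofold Mitsunobu cyclisation (PPh3, DIAD, THF) would close both O1–C2 bonds with inversion to give 17.

The weak points of this detour are possible epimerisation of the α-benzyloxy ketone in F2 and partial ionisation of the electron-rich benzylic alcohols in the Mitsunobu step.

Step 6. The aryl–rhodium species may add to the coumarin ring of 8 or of 9 and give oligomers, or transmetalation may be slow so that protodeboronation wins. The fallback changes the order of events so that the boron partner carries no enoate; it sets out from 7 and comes back at 11.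
- Bromocoumarin 7 would be dihydroxylated under the conditions of step 7 to the bromo diol lactone F4.
- F4 would be benzylated as in step 8 to the bromo bis(benzyl ether) lactone F5.
- F5 would be borylated (B2pin2, PdCl2(dppf), KOAc, dioxane, 85 °C) to the pinacol boronate F6.
- F6 would be added to 2 under the conditions of step 6 to give 11 directly.

The stereoisomer that arises from the minor enantiomer of F4 is then a diastereomer of 11 and is removed by chromatography.

Step 7. The ligand may give poor facial selectivity on this cyclic (Z)-enoate. The fallback gives up reagent control in favour of separation and recycling; it sets out from 9 and comes back at 9.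
- Dihydroxylation of 9 with OsO4 and NMO without ligand would give 10 together with the (3S,4S)-diol diastereomer F7, which are separated.
- F7 would be converted with 1,1′-thiocarbonyldiimidazole into the cyclic thionocarbonate F8.
- Corey–Winter elimination of F8 with P(OMe)3 would return the alkene 9 for another pass.

Further compounds
F1 | step 11 | bis(Weinreb amide) bisphenol from opening of both lactones of 11 | CON(C)C(=O)C[C@@H](c1cc([C@@H](OCc9ccccc9)[C@@H](OCc9ccccc9)C(=O)N(C)OC)c(O)c(OCc9ccccc9)c1OCc9ccccc9)c1ccc(OCc9ccccc9)c(OCc9ccccc9)c1O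
F2 | step 11 | bis(4-benzyloxyphenyl ketone) bisphenol | O=C(C[C@@H](c1cc([C@@H](OCc9ccccc9)[C@@H](OCc9ccccc9)C(=O)c2ccc(OCc9ccccc9)cc2)c(O)c(OCc9ccccc9)c1OCc9ccccc9)c1ccc(OCc9ccccc9)c(OCc9ccccc9)c1O)c1ccc(OCc9ccccc9)cc1
F3 | step 11 | bis(carbinol) bisphenol (upper carbinol R, lower carbinol S) | O[C@H](C[C@@H](c1cc([C@@H](OCc9ccccc9)[C@@H](OCc9ccccc9)[C@@H](O)c2ccc(OCc9ccccc9)cc2)c(O)c(OCc9ccccc9)c1OCc9ccccc9)c1ccc(OCc9ccccc9)c(OCc9ccccc9)c1O)c1ccc(OCc9ccccc9)cc1
F4 | step 6 | (3R,4R)-7,8-bis(benzyloxy)-6-bromo-3,4-dihydroxychroman-2-one | Brc1cc2c(c(OCc9ccccc9)c1OCc9ccccc9)OC(=O)[C@H](O)[C@@H]2O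
F5 | step 6 | (3R,4R)-3,4,7,8-tetrakis(benzyloxy)-6-bromochroman-2-one | Brc1cc2c(c(OCc9ccccc9)c1OCc9ccccc9)OC(=O)[C@H](OCc9ccccc9)[C@@H]2OCc9ccccc9
F6 | step 6 | (3R,4R)-3,4,7,8-tetrakis(benzyloxy)-6-(4,4,5,5-tetramethyl-1,3,2-dioxaborolan-2-yl)chroman-2-one | CC1(C)OB(OC1(C)C)c1cc2c(c(OCc9ccccc9)c1OCc9ccccc9)OC(=O)[C@H](OCc9ccccc9)[C@@H]2OCc9ccccc9
F7 | step 7 | (3S,4S)-diol diastereomer of 10 | O=C1C[C@@H](c2cc3c(c(OCc9ccccc9)c2OCc9ccccc9)OC(=O)[C@@H](O)[C@H]3O)c2ccc(OCc9ccccc9)c(OCc9ccccc9)c2O1
F8 | step 7 | cyclic 3,4-thionocarbonate of F7 | O=C1C[C@@H](c2cc3c(c(OCc9ccccc9)c2OCc9ccccc9)OC(=O)[C@H]4OC(=S)O[C@@H]34)c2ccc(OCc9ccccc9)c(OCc9ccccc9)c2O1
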